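The elm run taught me to keep books on incoming ligand, the limiting reagent of the flask, with 0.0600 M charged against 0.10 M of starting complex.

| flask | starting complex | incoming ligand | remark | time |
|---|---|---|---|---|
| elm | 0.067 M | 0.060 M | run made earlier |  |
| larch | 0.15 M | 0.060 M | run made earlier |  |
| maple | 0.10 M | 0.030 M | run made earlier |  |
| flask | 0.10 M | 0.0600 M |  | 30 min |

| run | time / min | complex with one exchanged / % | complex with two exchanged / % |
|---|---|---|---|
| elm | 0.667 | 28.2 | 0 |
| elm | 2.50 | 46.1 | 0.5 |
| elm | 8.00 | 37.3 | 0.6 |
| elm | 30.0 | 26.1 | 2.7 |
| larch | 0.667 | 23.4 | 0.8 |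
| larch | 2.50 | 29.9 | 0 |
| larch | 8.00 | 24.3 | 1.2 |
| larch | 30.0 | 17.9 | 0.4 |
| maple | 0.667 | 11.5 | 0 |
| maple | 2.50 | 21.3 | 0 |
| maple | 8.00 | 19.5 | 1.0 |
| maple | 30.0 | 15.0 | 1.0 |

(readings scatter by 1 percentage point)



- time, not beyond 30 min, at which the flask holds most complex with one exchanged
- the amount of complex with one exchanged, in percent of the starting complex charged, at that time

In elm, larch and maple the highest reading of complex with one exchanged came at 2.50 min, so I drew up the ledger there. In elm, 0.060 M of incoming ligand was charged. Complex with one exchanged held 0.0309 M and complex with two exchanged read 0.5% against a scatter of 1 percentage point; with that small reading set aside, 0.0291 M stayed unbooked, either free or in something unread.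

I wrote s = y·c_M/c_X, with y the highest reading of complex with one exchanged, c_M the charge of starting complex and c_X the charge of incoming ligand:

elm: s = 51.5%

larch: s = 74.7%

The flask has their ligand charge, and its complex charge lies between theirs, so I read along the straight line between them:

flask: s = 60.7%

This ligand share, the part of the charged incoming ligand standing as complex with one exchanged at the highest reading, is an estimate with the readings' scatter. It gave me a peak near 2.50 min of

s·c_X/c_M = 36.4%

The forecast said 40% (37% to 43%) at 3.2 min (2.2 min to 4.8 min): “The peak is therefore near 3 min, at about 40%”. My ledger stood lower than that.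

The flask peaked at 36.0% at 2.66 min.

    complex with one exchanged + incoming ligand ⇌ leaving ligand + complex with two exchanged (K = 3.94, k = 0.00816 M⁻¹ s⁻¹)
    incoming ligand ⇌ dormant form (K = 22.0, k = 0.00507 s⁻¹)
    starting complex + incoming ligand ⇌ leaving ligand + complex with one exchanged (K = 3.00, k = 0.189 M⁻¹ s⁻¹)

At that time the flask held 0.0156 M of dormant form, 26.0% of the incoming ligand charged, an unread entry beside the 12.0% of incoming ligand still free. The flask's ligand share came to 60.0%.

The neighbour flask with 0.036 M of incoming ligand has the starting complex charge of maple, whose share read 71.0%. Reading between maple and the flask gave s = 68.8%, hence an estimated peak of 24.8%. The computed peak of that neighbour flask was 24.1%.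

The earlier runs and the new flask are calculated on assumed constants; noise was put on by code.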